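**Retrosynthet­ic overview**

1. Target 15 ⇐ one-pot cleavage of two aryl methyl ethers and three tert-butyl esters of 14 ⇐ syn-dehydration across C3–C4 of 3-hydroxytetralin 13.
2. 13 ⇐ rhodium-catalysed asymmetric 4→6 ring expansion: the four-membered ring of benzocyclobutenol 4 (aryl C1 and C6, C7, C8 = C4a, C8a, C3, C4 of the target) is cut at C6–C7 and the two alkene carbons of acrylate 12 (C1 and C2 of the target) are inserted; bonds made C8a–C1 and C2–C3.
3. Enabling feature: C4 and the carboxyl-bearing C3 hang on the arene bond C4a–C8a, so arene–C4–C3(CO2R)–O can be stored as a strained benzocyclobutenol; C1/C2 are the β/α carbons of an acrylic ester carrying the pyranone (C4′) at C1; the C3 oxygen first triggers C–C cleavage and later leaves to give C3=C4.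
4. 4 ⇐ benzocyclobutene acid 1 (esterification, enolate hydroxylation); 12 ⇐ 2-pyranone from ethyl 3-methylbut-2-enoate and diethyl oxalate (vinylogous Claisen/lactonisation), then CH3 → CHO → acrylate.
5. Ring order: pyranone (step 3); arene and cyclobutene come with 1; the carbocyclic six-membered ring is formed last (step 7).

Key step: step 7

Assumption: racemic 3,4-dimethoxybicyclo[4.2.0]octa-1,3,5-triene-7-carboxylic acid (1) is taken as purchasable; it is the hydrolysis product of the commercial nitrile of the same skeleton.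

**Route**

Step 1
Reactants: 1 (±)-3,4-dimethoxybicyclo[4.2.0]octa-1,3,5-triene-7-carboxylic acid
Product: 2 tert-butyl (±)-3,4-dimethoxybicyclo[4.2.0]octa-1,3,5-triene-7-carboxylate
Conditions: Cl3CC(=NH)Ot-Bu, BF3·OEt2 (cat.), CH2Cl2–cyclohexane, rt
Reagents that add atoms: tert-butyl 2,2,2-trichloroacetimidate, CC(C)(C)OC(=N)C(Cl)(Cl)Cl
Why: Acid-catalysed O-alkylation of a carboxylic acid by a trichloroacetimidate (tert-butyl cation transfer) is mild enough for the strained benzocyclobutene, and no stereocentre is set.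

Step 2
Reactants: 2 tert-butyl (±)-3,4-dimethoxybicyclo[4.2.0]octa-1,3,5-triene-7-carboxylate
Product: 4 tert-butyl (±)-7-hydroxy-3,4-dimethoxybicyclo[4.2.0]octa-1,3,5-triene-7-carboxylate, via lithium ester enolate 3 (not isolated)
Conditions: LDA, THF, −78 °C; (camphorsulfonyl)oxaziridine, −78 → −40 °C; AcOH
Reagents that add atoms: (camphorsulfonyl)oxaziridine, CC1(C)C2CCC13CS(=O)(=O)N4OC34C2
Why: Electrophilic enolate hydroxylation with an N-sulfonyloxaziridine should give the tertiary α-hydroxy ester, the lithium counter-ion and cold quench keeping the alkoxide from electrocyclic ring opening; C7 is formed racemic, which suffices because it becomes a planar ketone carbon in step 7.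

Step 3
Reactants: 5 ethyl 3-methylbut-2-enoate; 6 diethyl oxalate
Product: 8 4-methyl-2-oxo-2H-pyran-6-carboxylic acid, via potassium dienolate 7 (not isolated)
Conditions: KOEt, EtOH–Et2O, 0 °C → rt; then conc. HCl, 100 °C
Reagents that add atoms: water, O
Why: Vinylogous (γ) Claisen condensation of the enoate dienolate with the oxalate, followed by acid-mediated enol lactonisation and ester hydrolysis, is the classical entry to 2-pyranone-6-carboxylic acids.

Step 4
Reactants: 8 4-methyl-2-oxo-2H-pyran-6-carboxylic acid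
Product: 9 tert-butyl 4-methyl-2-oxo-2H-pyran-6-carboxylate
Conditions: Cl3CC(=NH)Ot-Bu, BF3·OEt2 (cat.), CH2Cl2–cyclohexane, rt
Reagents that add atoms: tert-butyl 2,2,2-trichloroacetimidate, CC(C)(C)OC(=N)C(Cl)(Cl)Cl
Why: The same acid-catalysed trichloroacetimidate esterification avoids base, to which the 2-pyranone is sensitive.

Step 5
Reactants: 9 tert-butyl 4-methyl-2-oxo-2H-pyran-6-carboxylate
Product: 10 tert-butyl 4-formyl-2-oxo-2H-pyran-6-carboxylate
Conditions: SeO2, 1,4-dioxane, 100 °C
Reagents that add atoms: selenium dioxide, O=[Se]=O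
Why: Riley oxidation of the vinylogously activated 4-methyl group of a 2-pyranone (as for 4-methylcoumarins) should stop at the aldehyde.

Step 6
Reactants: 10 tert-butyl 4-formyl-2-oxo-2H-pyran-6-carboxylate; 11 tert-butyl 2-(triphenyl-λ5-phosphanylidene)acetate
Product: 12 tert-butyl (2E)-3-[6-(tert-butoxycarbonyl)-2-oxo-2H-pyran-4-yl]prop-2-enoate
Conditions: CH2Cl2, 0 °C → rt
Reagents that add atoms: none
Why: Wittig olefination with a stabilised ylide is selective for the aldehyde over the lactone carbonyl and should give the (E)-enoate.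

Step 7
Reactants: 4 tert-butyl (±)-7-hydroxy-3,4-dimethoxybicyclo[4.2.0]octa-1,3,5-triene-7-carboxylate; 12 tert-butyl (2E)-3-[6-(tert-butoxycarbonyl)-2-oxo-2H-pyran-4-yl]prop-2-enoate
Product: 13 di-tert-butyl (1R,2S,3R)-1-[6-(tert-butoxycarbonyl)-2-oxo-2H-pyran-4-yl]-3-hydroxy-6,7-dimethoxy-1,2,3,4-tetrahydronaphthalene-2,3-dicarboxylate
Conditions: [Rh(OH)((R)-BINAP)]2 (2.5 mol %), toluene, 60 °C, slow addition of 4 (1.3 equiv)
Reagents that add atoms: none
Why: Proposed new method: the rhodium(I) alkoxide of 4 should undergo β-carbon elimination of the strained C7–C(aryl) bond to an arylrhodium species with an ortho CH2–CO–CO2t-Bu arm, which adds 1,4 to enoate 12 (aryl to the acrylate β-carbon) and whose rhodium enolate then adds to the α-keto ester, the tertiary rhodium alkoxide being released by exchange with the next molecule of 4, so that the two alkene carbons are inserted into the four-membered ring. The closest known reaction types are the rhodium-catalysed [4+2] ring expansion of benzocyclobutenols with alkynes (same C(sp2)–C(sp3) cleavage, then addition to the unveiled ketone) and the rhodium/bisphosphine-catalysed asymmetric conjugate addition–aldol cyclisation of arylrhodium species. The only ring closed is the carbocycle, by a 6-(enolexo)-exo-trig aldol addition of C2 to the C3 ketone. C1 is set by the ligand (aryl delivery to the Re face of the acrylate β-carbon, expected for (R)-BINAP by analogy with (E)-enoates, the antipodal ligand being used if the sense proves opposite), C2 follows from C1 by allylic-strain control in the enolate (C1–H eclipsing the enolate, closure anti to the pyranone, hence 1,2-trans), and C3 from the rhodium-chelated transition state that places the hydroxyl cis to the C2 ester; both enantiomers of racemic 4 converge because C7 becomes the planar ketone carbon. The step needs aryl–C over alkyl–C cleavage (secured by the stronger Rh–aryl bond), insertion at the disubstituted acrylate and not at the trisubstituted pyranone alkenes, aryl attack β to the tert-butyl ester (rhodium oxa-π-allyl), and capture of the arylrhodium before it is protonated by the acidic aryl pyruvate, which the slow addition of 4 to excess catalyst-bound 12 is meant to secure.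

Step 8
Reactants: 13 di-tert-butyl (1R,2S,3R)-1-[6-(tert-butoxycarbonyl)-2-oxo-2H-pyran-4-yl]-3-hydroxy-6,7-dimethoxy-1,2,3,4-tetrahydronaphthalene-2,3-dicarboxylate
Product: 14 di-tert-butyl (1R,2S)-1-[6-(tert-butoxycarbonyl)-2-oxo-2H-pyran-4-yl]-6,7-dimethoxy-1,2-dihydronaphthalene-2,3-dicarboxylate
Conditions: Burgess reagent, toluene, 50 → 70 °C
Reagents that add atoms: none
Why: Burgess dehydration is a syn (Ei) elimination through the sulfamate ester, and since the C3–O bond is syn only to a C4 hydrogen (C2–H is trans to the hydroxyl) the arene- and ester-conjugated C3=C4 bond should form without touching C1 or C2.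

Step 9
Reactants: 14 di-tert-butyl (1R,2S)-1-[6-(tert-butoxycarbonyl)-2-oxo-2H-pyran-4-yl]-6,7-dimethoxy-1,2-dihydronaphthalene-2,3-dicarboxylate
Product: 15 (1R,2S)-1-(6-carboxy-2-oxo-2H-pyran-4-yl)-6,7-dihydroxy-1,2-dihydronaphthalene-2,3-dicarboxylic acid
Conditions: BBr3 (excess), CH2Cl2, −78 °C → rt; then H2O, 0 °C
Reagents that add atoms: none
Why: Lewis-acid dealkylation with boron tribromide cleaves both aryl methyl ethers and all three tert-butyl esters without base, which the 2-pyranone and the epimerisable C1 and C2 centres require, and aqueous hydrolysis of the boron esters frees the catechol and the three acids.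

**Compound list**

1 | (±)-3,4-dimethoxybicyclo[4.2.0]octa-1,3,5-triene-7-carboxylic acid | COc1cc2CC(C(=O)O)c2cc1OC | starting material
2 | tert-butyl (±)-3,4-dimethoxybicyclo[4.2.0]octa-1,3,5-triene-7-carboxylate | COc1cc2CC(C(=O)OC(C)(C)C)c2cc1OC | intermediate
3 | lithium ester enolate of 2 | COc1cc2CC(=C([O-])OC(C)(C)C)c2cc1OC.[Li+] | intermediate
4 | tert-butyl (±)-7-hydroxy-3,4-dimethoxybicyclo[4.2.0]octa-1,3,5-triene-7-carboxylate | COc1cc2CC(O)(C(=O)OC(C)(C)C)c2cc1OC | intermediate
5 | ethyl 3-methylbut-2-enoate | CCOC(=O)C=C(C)C | starting material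
6 | diethyl oxalate | CCOC(=O)C(=O)OCC | starting material
7 | potassium 1,6-diethoxy-4-methyl-1,6-dioxohexa-2,4-dien-2-olate (alkene isomers) | CCOC(=O)C([O-])=CC(C)=CC(=O)OCC.[K+] | intermediate
8 | 4-methyl-2-oxo-2H-pyran-6-carboxylic acid | Cc1cc(C(=O)O)oc(=O)c1 | intermediate
9 | tert-butyl 4-methyl-2-oxo-2H-pyran-6-carboxylate | Cc1cc(C(=O)OC(C)(C)C)oc(=O)c1 | intermediate
10 | tert-butyl 4-formyl-2-oxo-2H-pyran-6-carboxylate | O=Cc1cc(C(=O)OC(C)(C)C)oc(=O)c1 | intermediate
11 | tert-butyl 2-(triphenyl-λ5-phosphanylidene)acetate | CC(C)(C)OC(=O)C=P(c1ccccc1)(c1ccccc1)c1ccccc1 | starting material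
12 | tert-butyl (2E)-3-[6-(tert-butoxycarbonyl)-2-oxo-2H-pyran-4-yl]prop-2-enoate | CC(C)(C)OC(=O)/C=C/c1cc(C(=O)OC(C)(C)C)oc(=O)c1 | intermediate
13 | di-tert-butyl (1R,2S,3R)-1-[6-(tert-butoxycarbonyl)-2-oxo-2H-pyran-4-yl]-3-hydroxy-6,7-dimethoxy-1,2,3,4-tetrahydronaphthalene-2,3-dicarboxylate | CC(C)(C)OC(=O)[C@@]1(O)Cc2cc(OC)c(OC)cc2[C@@H](c2cc(C(=O)OC(C)(C)C)oc(=O)c2)[C@@H]1C(=O)OC(C)(C)C | intermediate
14 | di-tert-butyl (1R,2S)-1-[6-(tert-butoxycarbonyl)-2-oxo-2H-pyran-4-yl]-6,7-dimethoxy-1,2-dihydronaphthalene-2,3-dicarboxylate | CC(C)(C)OC(=O)C1=Cc2cc(OC)c(OC)cc2[C@@H](c2cc(C(=O)OC(C)(C)C)oc(=O)c2)[C@@H]1C(=O)OC(C)(C)C | intermediate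
15 | (1R,2S)-1-(6-carboxy-2-oxo-2H-pyran-4-yl)-6,7-dihydroxy-1,2-dihydronaphthalene-2,3-dicarboxylic acid | O=C(O)C1=Cc2cc(O)c(O)cc2[C@@H](c2cc(C(=O)O)oc(=O)c2)[C@@H]1C(=O)O | target

**Summary**

Total step count: 9. Longest linear sequence: 7 steps (steps 3–9).

Steps most likely to fail:

Step 7 (carries the label). What may go wrong: the arylrhodium intermediate is protonated by the enolisable aryl pyruvate before it inserts the β-substituted acrylate; aryl is transferred to the α-carbon (vinylogous addition through the pyranone); facial selectivity is low. The fallback uses known chemistry, a photoenolisation/Diels–Alder sequence, and sets out from 9. Radical bromination (NBS, AIBN, PhCF3, 80 °C) gives tert-butyl 4-(bromomethyl)-2-oxo-2H-pyran-6-carboxylate F1. Suzuki–Miyaura coupling with commercial (2-formyl-4,5-dimethoxyphenyl)boronic acid (Pd(PPh3)4, K3PO4, toluene–H2O) gives tert-butyl 4-[(2-formyl-4,5-dimethoxyphenyl)methyl]-2-oxo-2H-pyran-6-carboxylate F2. Irradiation at 366 nm with di-tert-butyl fumarate under Ti(Oi-Pr)4/TADDOL control (ligand enantiomer chosen for the 1R series; the (E)-hydroxy-o-quinodimethane adds endo with respect to the ester next to the hydroxyl) should give di-tert-butyl (1R,2S,3R,4R)-1-[6-(tert-butoxycarbonyl)-2-oxo-2H-pyran-4-yl]-4-hydroxy-6,7-dimethoxy-1,2,3,4-tetrahydronaphthalene-2,3-dicarboxylate F3. Anti-elimination of the benzylic C4 hydroxyl (MsCl, Et3N, CH2Cl2, 0 °C) brings the material back to the route at 14.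

Step 8. What may go wrong: sulfamate formation fails at the hindered tertiary carbinol, or elimination takes the C2 proton and destroys the C2 stereocentre. The fallback sets out from 13: alkoxide formation and xanthylation (NaHMDS, CS2, MeI, THF, −78 → 0 °C) give di-tert-butyl (1R,2S,3R)-1-[6-(tert-butoxycarbonyl)-2-oxo-2H-pyran-4-yl]-6,7-dimethoxy-3-{[(methylsulfanyl)carbonothioyl]oxy}-1,2,3,4-tetrahydronaphthalene-2,3-dicarboxylate F4. Chugaev syn-elimination (toluene, 90 °C) returns to 14.

Step 9. What may go wrong: tert-butyl cations alkylate the electron-rich ring, ether cleavage stops half-way, or strong acid attacks the styrenic C3=C4 bond. The fallback is a staged deprotection from 14: TFA with 1,3-dimethoxybenzene as cation scavenger (CH2Cl2, 0 °C → rt) gives (1R,2S)-1-(6-carboxy-2-oxo-2H-pyran-4-yl)-6,7-dimethoxy-1,2-dihydronaphthalene-2,3-dicarboxylic acid F5. Demethylation with BCl3/n-Bu4NI (CH2Cl2, −78 → 0 °C) then gives 15.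

**Further compounds**

F1 | step 7 | tert-butyl 4-(bromomethyl)-2-oxo-2H-pyran-6-carboxylate | BrCc1cc(C(=O)OC(C)(C)C)oc(=O)c1
F2 | step 7 | tert-butyl 4-[(2-formyl-4,5-dimethoxyphenyl)methyl]-2-oxo-2H-pyran-6-carboxylate | COc1cc(C=O)c(Cc2cc(C(=O)OC(C)(C)C)oc(=O)c2)cc1OC
F3 | step 7 | di-tert-butyl (1R,2S,3R,4R)-1-[6-(tert-butoxycarbonyl)-2-oxo-2H-pyran-4-yl]-4-hydroxy-6,7-dimethoxy-1,2,3,4-tetrahydronaphthalene-2,3-dicarboxylate | CC(C)(C)OC(=O)[C@H]1[C@@H](O)c2cc(OC)c(OC)cc2[C@@H](c2cc(C(=O)OC(C)(C)C)oc(=O)c2)[C@@H]1C(=O)OC(C)(C)C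
F4 | step 8 | di-tert-butyl (1R,2S,3R)-1-[6-(tert-butoxycarbonyl)-2-oxo-2H-pyran-4-yl]-6,7-dimethoxy-3-{[(methylsulfanyl)carbonothioyl]oxy}-1,2,3,4-tetrahydronaphthalene-2,3-dicarboxylate | CC(C)(C)OC(=O)[C@@]1(OC(=S)SC)Cc2cc(OC)c(OC)cc2[C@@H](c2cc(C(=O)OC(C)(C)C)oc(=O)c2)[C@@H]1C(=O)OC(C)(C)C
F5 | step 9 | (1R,2S)-1-(6-carboxy-2-oxo-2H-pyran-4-yl)-6,7-dimethoxy-1,2-dihydronaphthalene-2,3-dicarboxylic acid | O=C(O)C1=Cc2cc(OC)c(OC)cc2[C@@H](c2cc(C(=O)O)oc(=O)c2)[C@@H]1C(=O)O
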